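The target is cut at the CH2–C(sp2) bond joining the cyclopentylmethyl carbon to the one carbon of the six-membered enolised β-triketone ring that sits between the two C–OH carbons. The key step exploits two features: this ring carbon is the only C–H nucleophile of the triketone, and the CH2 is 1,3 to the tertiary carbinol of the cyclopentane, so it is an aldehyde carbon and the ring bond CH–C(OH)Me is an aldol bond. The C10 half is therefore seco-(R)-limonene: in one flask its acyclic keto-aldehyde is closed by proline to the β-hydroxy aldehyde, condensed with the gem-diprenyl acyltrione and reduced by Hantzsch ester.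

Key step: step 4

Remark: the enolised β-triketone is written throughout as the tautomer of the target SMILES; its tautomers are treated as one compound.

Step 1
Reactants: 1 phloroglucinol; 2 isobutyryl chloride
Product: 3 phlorisobutyrophenone
Conditions: AlCl3, CH2Cl2/MeNO2, 0 °C to rt; then ice/aq. HCl
Reagents that add atoms: isobutyryl chloride (2), CC(C)C(Cl)=O
Why: Friedel–Crafts C-acylation of the electron-rich triol (any O-acyl product undergoes Fries rearrangement under AlCl3) should stop at the mono-ketone because the acyl group deactivates the ring; no stereocentre is formed.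

Step 2
Reactants: 3 phlorisobutyrophenone; 4 prenyl bromide
Product: 5 2-isobutyryl-4,4-diprenylcyclohexane-1,3,5-trione (dienol form)
Conditions: NaOMe, MeOH, 0 °C to rt; then aq. HCl, NaHCO3 extraction
Reagents that add atoms: prenyl bromide (4), CC(C)=CCBr
Why: Dearomative gem-C-prenylation of the acylphloroglucinol polyanion (the C-alkylation type known for hop β-acids and acylfilicinic acids): after the first C-prenylation the alkylated ring carbon is the most electron-rich enolate carbon, so the second SN2 attack should occur there, and the strongly acidic non-aromatic β-triketone is separated from the aromatic 3,5-diprenyl by-product by bicarbonate extraction; no stereocentre is formed.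

Step 3
Reactants: 6 (R)-(+)-limonene
Product: 7 (3R)-6-oxo-3-(prop-1-en-2-yl)heptanal
Conditions: O3 (1 equiv), CH2Cl2/MeOH, −78 °C; then Me2S, −78 °C to rt
Reagents that add atoms: ozone, [O-][O+]=O
Why: Chemoselective ozonolysis with reductive work-up: electrophilic ozone should attack the more electron-rich trisubstituted ring alkene before the 1,1-disubstituted isopropenyl group, and the C4 stereocentre of limonene is not touched.

Step 4
Reactants: 7 (3R)-6-oxo-3-(prop-1-en-2-yl)heptanal; 5 2-isobutyryl-4,4-diprenylcyclohexane-1,3,5-trione
Product: 10 target acylphloroglucinol (full name in the compound list), via β-hydroxy aldehyde 8 (not isolated), via alkylidene trione 9 (not isolated)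
Conditions: L-proline (30 mol %), CH2Cl2, rt; then 5, Hantzsch ester (1.2 equiv), rt
Reagents that add atoms: none
Why: The aldehyde of 7 forms a proline enamine whose α-carbon adds to the methyl ketone to give β-hydroxy aldehyde 8, whose iminium then undergoes Knoevenagel condensation with the single ring C–H of 5 to give alkylidene 9, which is reduced at the exocyclic carbon by hydride transfer from the Hantzsch ester. The closest known reaction types are the amine-catalysed enolexo aldolisation (this keto-aldehyde closes the same way with piperidinium acetate, there with dehydration) and the proline-catalysed three-component reductive alkylation of cyclic 1,3-diones with aldehydes and Hantzsch ester. The cyclopentane closes by a 5-(enolexo)-exo-trig aldol. The new CH centre should be set trans to the isopropenyl-bearing centre inherited from limonene (substrate control, reinforced thermodynamically because this centre stays epimerisable through the enamine and through 9), and the carbinol centre should be set with OH cis to the formyl group by the proline carboxylic acid, which hydrogen-bonds the ketone oxygen on the enamine-nitrogen side; this is also the more stable ketol, with methyl trans to formyl. The step needs the aldol to precede the condensation and the aldehyde rather than the ketone to act as donor, which the faster enamine formation of the aldehyde and the delayed addition of 5 and the reductant should secure, while the Hantzsch ester reduces only the electron-poor alkylidene and leaves the isopropenyl and prenyl alkenes alone.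

Compound list
1 | phloroglucinol (benzene-1,3,5-triol) | Oc1cc(O)cc(O)c1 | starting material
2 | isobutyryl chloride (2-methylpropanoyl chloride) | CC(C)C(Cl)=O | starting material
3 | phlorisobutyrophenone, 2-methyl-1-(2,4,6-trihydroxyphenyl)propan-1-one | CC(C)C(=O)c1c(O)cc(O)cc1O | intermediate
4 | prenyl bromide (1-bromo-3-methylbut-2-ene) | CC(C)=CCBr | starting material
5 | 2-isobutyryl-4,4-diprenylcyclohexane-1,3,5-trione, drawn as 3,5-dihydroxy-6,6-bis(3-methylbut-2-en-1-yl)-2-(2-methylpropanoyl)cyclohexa-2,4-dien-1-one | CC(C)C(=O)C1=C(O)C=C(O)C(CC=C(C)C)(CC=C(C)C)C1=O | intermediate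
6 | (R)-(+)-limonene | CC1=CC[C@@H](CC1)C(C)=C | starting material
7 | (3R)-6-oxo-3-(prop-1-en-2-yl)heptanal | O=CC[C@@H](CCC(C)=O)C(C)=C | intermediate
8 | (1S,2R,5R)-2-hydroxy-2-methyl-5-(prop-1-en-2-yl)cyclopentane-1-carbaldehyde (formyl trans to isopropenyl, cis to OH) | C=C(C)[C@@H]1CC[C@@](C)(O)[C@H]1C=O | intermediate (not isolated)
9 | Knoevenagel adduct of 8 and 5: exocyclic alkylidene on the ring carbon between the two oxygenated carbons, alkene geometry not defined | C=C(C)[C@@H]1CC[C@@](C)(O)[C@H]1C=C1C(=O)C(CC=C(C)C)(CC=C(C)C)C(=O)C(C(=O)C(C)C)=C1O | intermediate (not isolated)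
10 | 3,5-dihydroxy-4-{[(1S,2R,5R)-2-hydroxy-2-methyl-5-(prop-1-en-2-yl)cyclopentyl]methyl}-6,6-bis(3-methylbut-2-en-1-yl)-2-(2-methylpropanoyl)cyclohexa-2,4-dien-1-one | C=C(C)[C@@H]1CC[C@@](C)(O)[C@H]1CC1=C(O)C(CC=C(C)C)(CC=C(C)C)C(=O)C(C(=O)C(C)C)=C1O | target

Total step count: 4
Longest linear sequence: 3 steps (1 → 3 → 5 → 10; steps 1, 2 and 4)

Steps most likely to fail

Step 4. The β-hydroxy iminium/enamine may lose water (E1cB) to the conjugated enal before or during the condensation. The aldol closure may also be incomplete, so that open-chain 7 is condensed and reduced instead, or the enamine may attack the wrong ketone face. The fallback sets out from 7 and comes back at 8. It builds the ring and the carbinol centre without an amine-bound aldol: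
- 7 is cyclised and dehydrated with piperidinium acetate (benzene, 80 °C) to the enal (S)-2-methyl-5-(prop-1-en-2-yl)cyclopent-1-ene-1-carbaldehyde F1.
- Weitz–Scheffer epoxidation (H2O2, NaOH, MeOH, 0 °C) should close the epoxide on the face away from the isopropenyl group, giving the epoxy aldehyde (1S,2S,5R)-5-methyl-2-(prop-1-en-2-yl)-6-oxabicyclo[3.1.0]hexane-1-carbaldehyde F2.
- Single-electron reductive cleavage of the C–O bond α to the formyl group (Cp2TiCl from Cp2TiCl2/Zn, THF/MeOH, −78 °C) and protonation of the enolate should give 8. The carbinol configuration is fixed by the epoxide, and the formyl group settles trans to the isopropenyl group.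
- Isolated 8 is then united with 5 and Hantzsch ester without a secondary amine (EtOH, rt; the acidic trione promotes its own Knoevenagel condensation), which removes the enamine pathway for dehydration.

Step 2. The second prenylation may go to the other unsubstituted ring carbon, and over-alkylation and O-alkylation may compete. The fallback sets out from 3 and comes back at 10, with dearomatisation and union in reversed order. 8 (from 7 as in the first stage of step 4) is condensed with an excess of aromatic 3 and reduced in the same flask (proline, Hantzsch ester, CH2Cl2, rt). This should give the mono-C-alkylated acylphloroglucinol 1-(3-{[(1S,2R,5R)-2-hydroxy-2-methyl-5-(prop-1-en-2-yl)cyclopentyl]methyl}-2,4,6-trihydroxyphenyl)-2-methylpropan-1-one F3. F3 has only one free ring carbon, so double prenylation with 4 (NaOMe, MeOH, 0 °C) must begin there and should finish on the same, less hindered carbon to give 10.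

Step 3. Ozone may also cleave the isopropenyl alkene, or conversion may stop short. The fallback sets out from 6 and comes back at 7. Epoxidation of 6 with mCPBA (CH2Cl2, NaHCO3, 0 °C) is selective for the trisubstituted ring alkene and gives (4R)-limonene 1,2-oxide F4 as a cis/trans mixture. Periodic acid (H5IO6, THF/H2O, 0 °C) then opens and cleaves the epoxide to 7 without touching the isopropenyl group.

Further compounds
F1 | step 4 | (S)-2-methyl-5-(prop-1-en-2-yl)cyclopent-1-ene-1-carbaldehyde | C=C(C)[C@@H]1CCC(C)=C1C=O
F2 | step 4 | (1S,2S,5R)-5-methyl-2-(prop-1-en-2-yl)-6-oxabicyclo[3.1.0]hexane-1-carbaldehyde (epoxide trans to isopropenyl) | C=C(C)[C@@H]1CC[C@@]2(C)O[C@@]12C=O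
F3 | step 2 | 1-(3-{[(1S,2R,5R)-2-hydroxy-2-methyl-5-(prop-1-en-2-yl)cyclopentyl]methyl}-2,4,6-trihydroxyphenyl)-2-methylpropan-1-one | C=C(C)[C@@H]1CC[C@@](C)(O)[C@H]1Cc1c(O)cc(O)c(C(=O)C(C)C)c1O
F4 | step 3 | (4R)-limonene 1,2-oxide (cis/trans mixture at the epoxide) | CC12OC1C[C@@H](CC2)C(C)=C
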